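## Structural features

The target is a germacranolide: a ten-membered carbocycle (numbered here C1–C10, with C14 the methyl on C10, C15 the hydroxymethyl on C4 and C11–C13 the lactone carbons) carrying a trans-fused α-methylene-γ-butyrolactone across C6 (oxygen) and C7 (C11), an (S)-2-methylbutanoate on O8, a free allylic hydroxyl on C1 and a free primary allylic hydroxyl on C15. The ring is a cyclodeca-1,6-diene: the trisubstituted alkenes C4=C5 and C9=C10 face each other across the ring and both are cis with respect to the ring path (4E by the CIP rules because of the hydroxymethyl group, 9Z). C6 (R), C7 (R) and C8 (R) are contiguous: an anti-1,3-diol (O6/O8) whose middle carbon carries C11 syn to O6 and anti to O8 in the zigzag sense, both carbinols being allylic. C1 (S) is isolated, 1,4 to O8 across C9=C10 and 1,5 to O15 through C4=C5. Fragile points are the α-methylene lactone (Michael acceptor), the epimerisable ester α-carbon, three allylic C–O bonds and a latent furan: once C1 is a ketone, a free 8-hydroxyl across the cis C9=C10 bond would close to a hemiketal and dehydrate. The real difficulty is the ten-membered ring with two cis trisubstituted alkenes of defined geometry together with the C6–C8 triad, because a direct macrocyclisation must control ring closure, alkene geometry and relative configuration at once. The key step exploits the array O1–C1···C5=C4–C15–O15: a ring ketone and an allylic alcohol oxygen flank C4=C5 exactly as the products of an epoxy-alcohol (Grob) fragmentation of a C1–C5 bond; reconnecting C1 to C5 gives a hydroazulene (five-membered ring C1–C5, seven-membered ring C1, C5–C10) whose seven-membered ring enforces the cis C9=C10 alkene.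

## Logic of the disconnections

26 ⇒ 25. The C1–H bond is cut (carbinol back to ketone). This leaves C1 as the carbonyl that a fragmentation produces and removes the only isolated stereocentre. The forward step must reduce an enone 1,2 under reagent control beside an α-methylene lactone, an ester and a free primary alcohol.

25 ⇒ 23 (key). The C4=C5 π bond, the C1=O π bond and the O15–H bond are traded for the C1–C5 σ bond and the C4–O bond of a 4,15-epoxide. The ten-membered ring with its two cis alkenes becomes a cis-fused bicyclo[5.3.0]decene, in which every stereocentre sits in a five- or seven-membered ring and C9=C10 is cis by ring size. The forward step needs the tertiary C1 alkoxide, the C4–O bond antiperiplanar to C1–C5, the epoxide oxygen cis to C6 on the five-membered ring (this fixes the C4=C5 geometry) and the 8-ester already in place (no furan formation).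

23 ⇒ 21 + 22. The ester C–O bond at O8 is cut. The acid is commercial, and late acylation keeps the epimerisable ester away from the earlier organometallic steps. The forward step must acylate the secondary O8 and leave the tertiary O1 untouched.

21 ⇒ 20 ⇒ 19. The O8–Si bond and the lactone O6–C12 bond are cut. The lactone opens to a γ-hydroxy acrylate whose free O6 is needed earlier as a directing group. The forward lactonisation must be neutral (epoxide, tertiary allylic alcohol) and must involve O6 only, which the silyl group on O8 guarantees.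

19 ⇒ 17. The C1–C10 bond is cut, giving a cyclopentanone and a (Z)-vinyl iodide. The seven-membered ring is opened to a monocyclic ketone. The forward step must add a vinyl metal to a ketone that bears an acidic α-hydrogen, an ester and an epoxide, and it must give the cis ring fusion; intramolecular delivery from the C5 side chain secures that.

17 ⇒ 16. The two C–O bonds of the epoxide are cut to the exocyclic C4=C15 alkene. The forward epoxidation must place oxygen on the alkene face cis to C6, against the steric bias; the free O6 hydroxyl is used to direct it.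

16 ⇒ 14 + 10. The C5–C6 bond is cut. The cyclopentane becomes a flat, achiral bromo enone, and the chiral information is confined to an open-chain aldehyde. The forward step must add the γ-bromo enone through its α-carbon (transposing the alkene to C4=C15) and attack the aldehyde in the Felkin–Anh sense to give O6 anti to O8.

14 ⇒ 13 ⇒ 12 ⇒ 4 + 8. The C7–C8 bond is cut (aldol); the auxiliary and the silyl group are tactical. C7 and C8 are set together by one auxiliary-controlled anti-aldol reaction. The forward step must enolise the itaconyl imide at C7 without conjugating the alkene and must tolerate a β-iodo enal.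

4 ⇒ 3 ⇒ 1 + 2; 8 ⇒ 7 ⇒ 5; 10 ⇒ 9. The itaconyl unit already contains C6, C7, C11, C12 and C13 at the correct oxidation levels. The iodo enal carries C8, C9, C10 and C14 with the Z geometry that later becomes the cis ring alkene. The bromo enone carries C1–C5 and C15.

## Other disconnections considered

Alternative 1: Cut C6–C7 and O6–C12 in the ten-membered ring. This is the disconnection that comes to mind first: an intramolecular CrCl2- or indium-mediated Barbier allylation of the ω-formyl (Z)-2-(bromomethyl)enoate A1 would close the ring and the lactone in one step. It is set aside because both cis trisubstituted alkenes must first be built separately on an open chain. The macrocyclisation must then control C6 and C7 relative to C8 from a flexible ten-membered transition state, and it needs high dilution. In the chosen plan all stereocentres are made in acyclic or five- to seven-membered settings and the ten-membered ring arises by bond cleavage, with no entropic cost.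

Alternative 2: Cut C9=C10 (or C4=C5) and close the ring by olefin metathesis of the triene lactone A2 with a ruthenium carbene. A trisubstituted alkene in a ten-membered ring forms slowly by metathesis, and its geometry is under thermodynamic rather than mechanistic control. The 1,1-disubstituted C11=C13 and the C4=C5 alkenes can also enter the catalytic cycle (ring contraction, oligomers). The fragmentation fixes one alkene by ring size and the other by a stereospecific anti elimination.

Alternative 3: Cut C6–C7 by a [2,3]-Wittig ring contraction of the 13-membered bis-allylic ether A3 (oxygen bridging C6 and C13). It would form C6–C7, the C6 hydroxyl and the C11=C13 methylene together. There are two competing α-oxy allylic deprotonation sites (C6 and C13) and a possible [1,2]-shift. The strong base excludes the ester and the lactone, so C12 must be oxidised later beside two other allylic alcohols. The 13-membered ether still needs two preformed cis alkenes and a macrocyclisation of its own. The relative configuration at C6/C7 would depend on a transition state that cannot be predicted with confidence, and the route would be longer.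

Key step: step 15

Remark: in step 6 the MgBr2-catalysed anti-aldol of the (R)-thiazolidinethione is assumed to take place on the Z-enolate face remote from the benzyl group (non-chelated model); if the opposite anti adduct formed, the enantiomeric auxiliary would be used with no other change.

## Steps

Step 1
Reactants: 1 itaconic anhydride; 2 (R)-4-benzyl-1,3-thiazolidine-2-thione
Product: 3 4-[(4R)-4-benzyl-2-thioxo-1,3-thiazolidin-3-yl]-2-methylidene-4-oxobutanoic acid
Conditions: NaH, THF, −78 to 0 °C; then 1 M HCl
Reagents that add atoms: none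
Why: N-acylation of the sodium salt of 2 by opening of the cyclic anhydride at its more electrophilic, non-conjugated carbonyl (C6); the conjugated acid (C12) stays free. Low temperature avoids base-induced isomerisation of the itaconyl unit.

Step 2
Reactants: 3 4-[(4R)-4-benzyl-2-thioxo-1,3-thiazolidin-3-yl]-2-methylidene-4-oxobutanoic acid
Product: 4 methyl 4-[(4R)-4-benzyl-2-thioxo-1,3-thiazolidin-3-yl]-2-methylidene-4-oxobutanoate
Conditions: TMSCHN2, PhMe/MeOH (4:1), 0 °C
Reagents that add atoms: (trimethylsilyl)diazomethane, C[Si](C)(C)C=[N+]=[N-]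
Why: O-methylation of the carboxylic acid by diazomethane released in the flask; the neutral conditions spare the thioimide and the exocyclic alkene.

Step 3
Reactants: 5 but-2-yn-1-ol
Product: 7 (Z)-3-iodobut-2-en-1-ol, via cyclic vinylalanate 6 (not isolated)
Conditions: Red-Al (NaAlH2(OCH2CH2OMe)2), THF, 0 °C to rt; then I2, THF, −78 °C
Reagents that add atoms: iodine, II
Why: Hydroxyl-directed trans-hydroalumination of the propargylic alcohol puts aluminium on the distal carbon inside the five-membered alanate; iodinolysis with retention gives the vinyl iodide with I and CH2OH cis.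

Step 4
Reactants: 7 (Z)-3-iodobut-2-en-1-ol
Product: 8 (Z)-3-iodobut-2-enal
Conditions: MnO2, CH2Cl2, rt, dark
Reagents that add atoms: none
Why: Allylic alcohol oxidation on activated MnO2; the Z geometry is retained.

Step 5
Reactants: 9 3-methylcyclopent-2-en-1-one
Product: 10 3-(bromomethyl)cyclopent-2-en-1-one
Conditions: NBS, AIBN (cat.), PhCF3, 80 °C
Reagents that add atoms: N-bromosuccinimide, O=C1CCC(=O)N1Br
Why: Wohl–Ziegler radical bromination at the γ-methyl group of the enone.

Step 6
Reactants: 4 methyl 4-[(4R)-4-benzyl-2-thioxo-1,3-thiazolidin-3-yl]-2-methylidene-4-oxobutanoate; 8 (Z)-3-iodobut-2-enal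
Product: 12 (4R)-4-benzyl-3-[(2R,3S,4Z)-3-hydroxy-5-iodo-2-(3-methoxy-3-oxoprop-1-en-2-yl)hex-4-enoyl]-1,3-thiazolidine-2-thione, via TMS ether 11 (not isolated)
Conditions: MgBr2·OEt2 (10 mol%), Et3N, TMSCl, EtOAc, rt; then 1 M HCl/THF, 0 °C
Reagents that add atoms: none
Why: MgBr2-catalysed direct anti-aldol of an N-acylthiazolidinethione with an unsaturated aldehyde (soft enolisation, silyl trapping of the aldolate). The Z-enolate reacts at C7 (α, as itaconate enolates do) on the face remote from the benzyl group, setting C7 and, anti to it, C8. Silylation keeps O8 from lactonising onto C12 until the brief acidic work-up.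

Step 7
Reactants: 12 (4R)-4-benzyl-3-[(2R,3S,4Z)-3-hydroxy-5-iodo-2-(3-methoxy-3-oxoprop-1-en-2-yl)hex-4-enoyl]-1,3-thiazolidine-2-thione
Product: 13 (4R)-4-benzyl-3-[(2R,3S,4Z)-3-(tert-butyldimethylsilyloxy)-5-iodo-2-(3-methoxy-3-oxoprop-1-en-2-yl)hex-4-enoyl]-1,3-thiazolidine-2-thione
Conditions: TBSOTf, 2,6-lutidine, CH2Cl2, −78 °C
Reagents that add atoms: tert-butyldimethylsilyl trifluoromethanesulfonate, CC(C)(C)[Si](C)(C)OS(=O)(=O)C(F)(F)F
Why: Silylation of the secondary allylic alcohol; blocking O8 ensures that only O6 can later close the lactone with C12.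

Step 8
Reactants: 13 (4R)-4-benzyl-3-[(2R,3S,4Z)-3-(tert-butyldimethylsilyloxy)-5-iodo-2-(3-methoxy-3-oxoprop-1-en-2-yl)hex-4-enoyl]-1,3-thiazolidine-2-thione
Product: 14 methyl (3R,4S,5Z)-4-(tert-butyldimethylsilyloxy)-3-formyl-6-iodo-2-methylidenehept-5-enoate
Conditions: DIBAL-H (iBu2AlH, 1.1 equiv), CH2Cl2, −78 °C; Rochelle salt
Reagents that add atoms: none
Why: N-acylthiazolidinethiones are reduced by DIBAL-H at −78 °C directly to aldehydes through a stable tetrahedral aluminate, much faster than the conjugated methyl ester. The auxiliary is recovered and the aldehyde is used at once to avoid conjugation of the β,γ-alkene.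

Step 9
Reactants: 14 methyl (3R,4S,5Z)-4-(tert-butyldimethylsilyloxy)-3-formyl-6-iodo-2-methylidenehept-5-enoate; 10 3-(bromomethyl)cyclopent-2-en-1-one
Product: 16 methyl (3S,4S,5Z)-4-(tert-butyldimethylsilyloxy)-3-{(S)-hydroxy[(1R)-2-methylidene-5-oxocyclopentyl]methyl}-6-iodo-2-methylidenehept-5-enoate, via allylindium dibromide 15 (not isolated)
Conditions: In powder, THF/H2O (1:1), rt
Reagents that add atoms: none
Why: Indium-mediated Barbier (vinylogous Reformatsky) allylation: 15 adds through its γ-carbon C5 (SE2′) in a chair transition state, forming C5–C6 and the exocyclic C4=C15 alkene with O6 anti to C1 about the new bond. Felkin–Anh attack anti to the bulky silyloxy-bearing C8 branch gives the 6,8-anti carbinol. The acrylate, the vinyl iodide and the silyl ether are inert to the organoindium.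

Step 10
Reactants: 16 methyl (3S,4S,5Z)-4-(tert-butyldimethylsilyloxy)-3-{(S)-hydroxy[(1R)-2-methylidene-5-oxocyclopentyl]methyl}-6-iodo-2-methylidenehept-5-enoate
Product: 17 methyl (3S,4S,5Z)-4-(tert-butyldimethylsilyloxy)-3-{(S)-hydroxy[(3S,4S)-5-oxo-1-oxaspiro[2.4]heptan-4-yl]methyl}-6-iodo-2-methylidenehept-5-enoate
Conditions: VO(acac)2 (5 mol%), t-BuOOH, CH2Cl2, 0 °C
Reagents that add atoms: tert-butyl hydroperoxide, CC(C)(C)OO
Why: Hydroxyl-directed epoxidation of a homoallylic alcohol: the vanadate ester of O6 delivers oxygen to the face of C4=C15 on which the C5–C6 bond lies (epoxide oxygen cis to C6). The acrylate and the iodoalkene are electron-poor and do not react.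

Step 11
Reactants: 17 methyl (3S,4S,5Z)-4-(tert-butyldimethylsilyloxy)-3-{(S)-hydroxy[(3S,4S)-5-oxo-1-oxaspiro[2.4]heptan-4-yl]methyl}-6-iodo-2-methylidenehept-5-enoate
Product: 19 methyl 8β-(tert-butyldimethylsilyloxy)-4β,15-epoxy-1α,6α-dihydroxy-5αH,7αH-guaia-9,11(13)-dien-12-oate, via vinylchromium dichloride 18 (not isolated)
Conditions: CrCl2 (6 equiv), NiCl2 (2 mol%), DMSO, rt
Reagents that add atoms: none
Why: Intramolecular Nozaki–Hiyama–Kishi reaction: zerovalent nickel inserts into C–I, transmetalation gives 18 with retention of the Z geometry, and 1,2-addition to the C1 ketone closes the seven-membered ring. The tether from C5 reaches only the ketone face syn to C6, so the hydroazulene is cis-fused (1-OH cis to H5). The organochromium is not basic and does not touch the ester, the epoxide or the acidic C5–H.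

Step 12
Reactants: 19 methyl 8β-(tert-butyldimethylsilyloxy)-4β,15-epoxy-1α,6α-dihydroxy-5αH,7αH-guaia-9,11(13)-dien-12-oate
Product: 20 8β-(tert-butyldimethylsilyloxy)-4β,15-epoxy-1α-hydroxy-5αH,7αH-guaia-9,11(13)-dien-12,6α-olide
Conditions: Bu2SnO (10 mol%), toluene, 80 °C
Reagents that add atoms: none
Why: Neutral tin-catalysed transesterification closes the five-membered lactone from O6 (O8 is silylated; the tertiary O1 would need a seven-membered ring). C6 and C7 already carry the trans relationship.

Step 13
Reactants: 20 8β-(tert-butyldimethylsilyloxy)-4β,15-epoxy-1α-hydroxy-5αH,7αH-guaia-9,11(13)-dien-12,6α-olide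
Product: 21 4β,15-epoxy-1α,8β-dihydroxy-5αH,7αH-guaia-9,11(13)-dien-12,6α-olide
Conditions: TBAF (Bu4NF), AcOH (1:1), THF, 0 °C to rt
Reagents that add atoms: none
Why: Fluoride desilylation; the acetic acid buffer protects the α-methylene lactone and prevents an alkoxide-driven fragmentation before O8 is acylated.

Step 14
Reactants: 21 4β,15-epoxy-1α,8β-dihydroxy-5αH,7αH-guaia-9,11(13)-dien-12,6α-olide; 22 (S)-2-methylbutanoic acid
Product: 23 4β,15-epoxy-1α-hydroxy-8β-[(2S)-2-methylbutanoyloxy]-5αH,7αH-guaia-9,11(13)-dien-12,6α-olide
Conditions: DCC, DMAP (cat.), CH2Cl2, 0 °C to rt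
Reagents that add atoms: none
Why: Steglich esterification of the secondary allylic O8; the tertiary O1 is not acylated, and the low temperature limits epimerisation of the acid.

Step 15
Reactants: 23 4β,15-epoxy-1α-hydroxy-8β-[(2S)-2-methylbutanoyloxy]-5αH,7αH-guaia-9,11(13)-dien-12,6α-olide
Product: 25 (4E,6R,7R,8R,9Z)-15-hydroxy-8-[(2S)-2-methylbutanoyloxy]-1-oxogermacra-4,9,11(13)-trien-12,6-olide, via titanium alkoxide 24 (not isolated)
Conditions: Ti(OiPr)4 (1.5 equiv), CH2Cl2, 0 to 40 °C; aq. tartrate work-up
Reagents that add atoms: none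
Why: Ligand exchange gives the C1 titanium alkoxide 24, in which the metal also activates the epoxide oxygen; the O1 lone pair pushes, the ring-fusion C1–C5 σ bond breaks, C4=C5 forms and the C4–O bond of the epoxide opens, so C1 becomes the ketone and the epoxide oxygen becomes O15 (Grob-type epoxy-alcohol fragmentation, the known route from fused bicyclic tertiary 3,4-epoxy alcohols to medium-ring hydroxy enones). No ring is closed: the five- and seven-membered rings merge into the ten-membered ring by cleavage of their common bond. No stereocentre is created; C1, C4 and C5 are erased while C6, C7, C8 and the ester centre are not touched. The C4=C5 geometry is fixed stereospecifically by the antiperiplanar, concerted course: the epoxide oxygen is cis to C6 on the five-membered ring, so C3 and C6 end cis (ring-cis, C15 trans to C6), and C9=C10 keeps the cis geometry of the former seven-membered ring. The required alignment (C4–O anti to C1–C5, C6 pseudo-axial on the five-membered ring) is available only in the cis-fused hydroazulene, which steps 9 to 11 provide. Release of epoxide strain and formation of the conjugated enone drive the reaction. The ester already on O8 keeps the (Z)-γ-oxy enone from closing to a furan, and a Lewis-acidic titanium alkoxide instead of a free alkali alkoxide spares the α-methylene lactone and the ester.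

Step 16
Reactants: 25 (4E,6R,7R,8R,9Z)-15-hydroxy-8-[(2S)-2-methylbutanoyloxy]-1-oxogermacra-4,9,11(13)-trien-12,6-olide
Product: 26 (1S,4E,6R,7R,8R,9Z)-1,15-dihydroxy-8-[(2S)-2-methylbutanoyloxy]germacra-4,9,11(13)-trien-12,6-olide (CNP0526758.1)
Conditions: (R)-Me-CBS oxazaborolidine (0.5 equiv), catecholborane (excess), toluene, −78 °C
Reagents that add atoms: none
Why: Corey–Bakshi–Shibata 1,2-reduction of the enone under reagent control: the α-branched alkenyl side (C10) acts as the large group and C2H2 as the small one, so the (R)-catalyst should give the (1S)-carbinol. Catecholborane at −78 °C should leave the lactone, the ester and the alkenes alone; the free O15–H only consumes one equivalent.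

## Compound list

1 | itaconic anhydride (3-methylideneoxolane-2,5-dione) | C=C1CC(=O)OC1=O | starting material
2 | (R)-4-benzyl-1,3-thiazolidine-2-thione | S=C1N[C@H](Cc2ccccc2)CS1 | starting material
3 | 4-[(4R)-4-benzyl-2-thioxo-1,3-thiazolidin-3-yl]-2-methylidene-4-oxobutanoic acid | OC(=O)C(=C)CC(=O)N1C(=S)SC[C@H]1Cc1ccccc1 | intermediate
4 | methyl 4-[(4R)-4-benzyl-2-thioxo-1,3-thiazolidin-3-yl]-2-methylidene-4-oxobutanoate | COC(=O)C(=C)CC(=O)N1C(=S)SC[C@H]1Cc1ccccc1 | intermediate
5 | but-2-yn-1-ol | CC#CCO | starting material
6 | cyclic vinylalanate (sodium 2,2-bis(2-methoxyethoxy)-3-methyl-2,5-dihydro-1,2-oxaaluminol-2-uide) | CC1=CCO[Al-]1(OCCOC)OCCOC.[Na+] | intermediate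
7 | (Z)-3-iodobut-2-en-1-ol | C/C(I)=C/CO | intermediate
8 | (Z)-3-iodobut-2-enal | C/C(I)=C/C=O | intermediate
9 | 3-methylcyclopent-2-en-1-one | CC1=CC(=O)CC1 | starting material
10 | 3-(bromomethyl)cyclopent-2-en-1-one | BrCC1=CC(=O)CC1 | intermediate
11 | TMS ether of 12: (4R)-4-benzyl-3-[(2R,3S,4Z)-5-iodo-2-(3-methoxy-3-oxoprop-1-en-2-yl)-3-(trimethylsilyloxy)hex-4-enoyl]-1,3-thiazolidine-2-thione | O=C([C@H](C(=C)C(=O)OC)[C@H](O[Si](C)(C)C)/C=C(/C)I)N1C(=S)SC[C@H]1Cc1ccccc1 | intermediate
12 | (4R)-4-benzyl-3-[(2R,3S,4Z)-3-hydroxy-5-iodo-2-(3-methoxy-3-oxoprop-1-en-2-yl)hex-4-enoyl]-1,3-thiazolidine-2-thione | O=C([C@H](C(=C)C(=O)OC)[C@H](O)/C=C(/C)I)N1C(=S)SC[C@H]1Cc1ccccc1 | intermediate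
13 | (4R)-4-benzyl-3-[(2R,3S,4Z)-3-(tert-butyldimethylsilyloxy)-5-iodo-2-(3-methoxy-3-oxoprop-1-en-2-yl)hex-4-enoyl]-1,3-thiazolidine-2-thione | O=C([C@H](C(=C)C(=O)OC)[C@H](O[Si](C)(C)C(C)(C)C)/C=C(/C)I)N1C(=S)SC[C@H]1Cc1ccccc1 | intermediate
14 | methyl (3R,4S,5Z)-4-(tert-butyldimethylsilyloxy)-3-formyl-6-iodo-2-methylidenehept-5-enoate | O=C[C@H](C(=C)C(=O)OC)[C@H](O[Si](C)(C)C(C)(C)C)/C=C(/C)I | intermediate
15 | [(3-oxocyclopent-1-en-1-yl)methyl]indium dibromide | O=C1C=C(C[In](Br)Br)CC1 | intermediate
16 | methyl (3S,4S,5Z)-4-(tert-butyldimethylsilyloxy)-3-{(S)-hydroxy[(1R)-2-methylidene-5-oxocyclopentyl]methyl}-6-iodo-2-methylidenehept-5-enoate | O=C1CCC(=C)[C@@H]1[C@@H](O)[C@H](C(=C)C(=O)OC)[C@H](O[Si](C)(C)C(C)(C)C)/C=C(/C)I | intermediate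
17 | methyl (3S,4S,5Z)-4-(tert-butyldimethylsilyloxy)-3-{(S)-hydroxy[(3S,4S)-5-oxo-1-oxaspiro[2.4]heptan-4-yl]methyl}-6-iodo-2-methylidenehept-5-enoate | O=C1CC[C@@]2(CO2)[C@@H]1[C@@H](O)[C@H](C(=C)C(=O)OC)[C@H](O[Si](C)(C)C(C)(C)C)/C=C(/C)I | intermediate
18 | vinylchromium dichloride derived from 17 (CrCl2 in place of I) | O=C1CC[C@@]2(CO2)[C@@H]1[C@@H](O)[C@H](C(=C)C(=O)OC)[C@H](O[Si](C)(C)C(C)(C)C)/C=C(/C)[Cr](Cl)Cl | intermediate
19 | methyl 8β-(tert-butyldimethylsilyloxy)-4β,15-epoxy-1α,6α-dihydroxy-5αH,7αH-guaia-9,11(13)-dien-12-oate (cis-fused hydroazulene, epoxide oxygen on the β face of C4) | O[C@@]12CC[C@@]3(CO3)[C@@H]1[C@@H](O)[C@H](C(=C)C(=O)OC)[C@H](O[Si](C)(C)C(C)(C)C)C=C2C | intermediate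
20 | 8β-(tert-butyldimethylsilyloxy)-4β,15-epoxy-1α-hydroxy-5αH,7αH-guaia-9,11(13)-dien-12,6α-olide | O[C@@]12CC[C@@]3(CO3)[C@@H]1[C@H]1OC(=O)C(=C)[C@@H]1[C@H](O[Si](C)(C)C(C)(C)C)C=C2C | intermediate
21 | 4β,15-epoxy-1α,8β-dihydroxy-5αH,7αH-guaia-9,11(13)-dien-12,6α-olide | O[C@@]12CC[C@@]3(CO3)[C@@H]1[C@H]1OC(=O)C(=C)[C@@H]1[C@H](O)C=C2C | intermediate
22 | (S)-2-methylbutanoic acid | CC[C@H](C)C(=O)O | starting material
23 | 4β,15-epoxy-1α-hydroxy-8β-[(2S)-2-methylbutanoyloxy]-5αH,7αH-guaia-9,11(13)-dien-12,6α-olide | O[C@@]12CC[C@@]3(CO3)[C@@H]1[C@H]1OC(=O)C(=C)[C@@H]1[C@H](OC(=O)[C@@H](C)CC)C=C2C | intermediate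
24 | 1-O-(triisopropoxytitanium) alkoxide of 23 | CC(C)O[Ti](OC(C)C)(OC(C)C)O[C@@]12CC[C@@]3(CO3)[C@@H]1[C@H]1OC(=O)C(=C)[C@@H]1[C@H](OC(=O)[C@@H](C)CC)C=C2C | intermediate
25 | (4E,6R,7R,8R,9Z)-15-hydroxy-8-[(2S)-2-methylbutanoyloxy]-1-oxogermacra-4,9,11(13)-trien-12,6-olide | C=C1C(=O)O[C@@H]2/C=C(/CO)CCC(=O)/C(C)=C\[C@@H](OC(=O)[C@@H](C)CC)[C@@H]12 | intermediate
26 | (1S,4E,6R,7R,8R,9Z)-1,15-dihydroxy-8-[(2S)-2-methylbutanoyloxy]germacra-4,9,11(13)-trien-12,6-olide (CNP0526758.1) | C=C1C(=O)O[C@@H]2/C=C(/CO)CC[C@H](O)/C(C)=C\[C@@H](OC(=O)[C@@H](C)CC)[C@@H]12 | target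

## Step count and least certain steps

Total: 16 steps. Longest linear sequence: 13 steps (steps 1, 2 and 6 to 16); steps 3–4 and step 5 make the two side fragments.

Step 15 (key). The fragmentation may stall for lack of antiperiplanar alignment if the five-membered ring prefers the conformer with C6 pseudo-equatorial. Alternatively the Lewis acid may divert the 2,2-disubstituted epoxide into a hydride shift to the aldehyde, or the isopropoxide ligands may exchange with the ester. Fallback, from 23 back to 25: replace the polar push by an alkoxy-radical β-scission (CeCl3 (cat.), Bu4NCl, 400 nm light, MeCN). Ligand-to-metal charge transfer in the tetravalent cerium alkoxide gives the O1 radical. Cleavage of C1–C5 gives the C5 radical, which opens the adjacent epoxide to C4=C5 and the O15 radical, and trivalent cerium reduces this back. No new isolable compound is formed. The alkene geometry is then set by ring conformation, not by a stereospecific anti elimination.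

Step 11. Vinylchromium reagents add to ketones slowly, so protodehalogenation of the vinyl iodide or Lewis-acid opening of the β,γ-epoxy ketone to the γ-hydroxy enone could compete with ring closure. Fallback, from 17 back to 19: iodine–lithium exchange with t-BuLi (3.1 equiv, THF/Et2O, −100 °C) followed by intramolecular 1,2-addition of the vinyllithium to the ketone (anionic Barbier-type cyclisation, no chromium). No new isolable compound is formed. Its own weak point is competing attack on the methyl ester.

Step 9. Facial selection on the α-branched aldehyde may be poor, because the planar acrylate branch and the silyloxy branch compete for the antiperiplanar position, which would give the C6 epimer. The β,γ-unsaturated ketone may also slip into conjugation during the reaction. Fallback, from 10 and 14 back to 16: convert 10 with B2pin2 and Pd2(dba)3 (cat.) into 3-[(4,4,5,5-tetramethyl-1,3,2-dioxaborolan-2-yl)methyl]cyclopent-2-en-1-one F1 and add it to 14 under catalysis by the chiral phosphoric acid (R)-TRIP (toluene, −30 °C). The catalyst then controls the aldehyde face (Re-face addition gives the 6S carbinol of 16), and the closed chair transition state is kept.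

Step 6. Soft enolisation of the itaconyl imide may be followed by migration of the alkene into conjugation or by reaction at the γ-carbon. Triethylamine may also undergo addition–elimination at the β-iodo enal, and the facial sense may not be as assumed. Fallback, from F6 and 8 back to 14: make the imide F6 as in steps 1 and 2 (auxiliary enantiomer matched to the required C7 and C8 configuration), preform its dibutylboron Z-enolate (Bu2BOTf, iPr2NEt, CH2Cl2, −78 °C) and add it to 8 precomplexed with Et2AlCl. This is a stoichiometric enolate and an open transition state, which also gives the anti adduct and needs no free tertiary amine beside the iodo enal. The adduct F7 is taken on to 14 as in steps 7 and 8.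

Step 16. The conformation of the ten-membered ring may override reagent control, and hydride may be delivered 1,4 or to the α-methylene lactone. Fallback, from 25 back to 26: silylate O15 (TBSCl, imidazole) to give the 15-O-TBS enone F2 and reduce under substrate control (NaBH4, CeCl3·7H2O, MeOH, −78 °C; Luche). If the (1R)-alcohol F3 results, invert it by a Mitsunobu reaction with formic acid (DIAD, PPh3) to the (1S)-formate F4. Cleave the formate (KHCO3 (cat.), MeOH, 0 °C) to the (1S)-alcohol F5 and remove the silyl group (HF·pyridine, THF) to reach 26.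

## Further compounds

F0 | step 15 | none | none
F0 | step 11 | none | none
F1 | step 9 | 3-[(4,4,5,5-tetramethyl-1,3,2-dioxaborolan-2-yl)methyl]cyclopent-2-en-1-one | O=C1C=C(CB2OC(C)(C)C(C)(C)O2)CC1
F0 | step 6 | see F6 and F7 | none
F2 | step 16 | (4E,6R,7R,8R,9Z)-15-(tert-butyldimethylsilyloxy)-8-[(2S)-2-methylbutanoyloxy]-1-oxogermacra-4,9,11(13)-trien-12,6-olide | C=C1C(=O)O[C@@H]2/C=C(/CO[Si](C)(C)C(C)(C)C)CCC(=O)/C(C)=C\[C@@H](OC(=O)[C@@H](C)CC)[C@@H]12
F3 | step 16 | (1R,4E,6R,7R,8R,9Z)-15-(tert-butyldimethylsilyloxy)-1-hydroxy-8-[(2S)-2-methylbutanoyloxy]germacra-4,9,11(13)-trien-12,6-olide | C=C1C(=O)O[C@@H]2/C=C(/CO[Si](C)(C)C(C)(C)C)CC[C@@H](O)/C(C)=C\[C@@H](OC(=O)[C@@H](C)CC)[C@@H]12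
F4 | step 16 | (1S,4E,6R,7R,8R,9Z)-15-(tert-butyldimethylsilyloxy)-1-formyloxy-8-[(2S)-2-methylbutanoyloxy]germacra-4,9,11(13)-trien-12,6-olide | C=C1C(=O)O[C@@H]2/C=C(/CO[Si](C)(C)C(C)(C)C)CC[C@H](OC=O)/C(C)=C\[C@@H](OC(=O)[C@@H](C)CC)[C@@H]12
F5 | step 16 | (1S,4E,6R,7R,8R,9Z)-15-(tert-butyldimethylsilyloxy)-1-hydroxy-8-[(2S)-2-methylbutanoyloxy]germacra-4,9,11(13)-trien-12,6-olide | C=C1C(=O)O[C@@H]2/C=C(/CO[Si](C)(C)C(C)(C)C)CC[C@H](O)/C(C)=C\[C@@H](OC(=O)[C@@H](C)CC)[C@@H]12
F6 | step 6 | methyl 4-(4-benzyl-2-thioxo-1,3-thiazolidin-3-yl)-2-methylidene-4-oxobutanoate (one enantiomer; the auxiliary is drawn without stereodescriptors here and in F7) | COC(=O)C(=C)CC(=O)N1C(=S)SCC1Cc1ccccc1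
F7 | step 6 | 4-benzyl-3-[(2R,3S,4Z)-3-hydroxy-5-iodo-2-(3-methoxy-3-oxoprop-1-en-2-yl)hex-4-enoyl]-1,3-thiazolidine-2-thione | O=C([C@H](C(=C)C(=O)OC)[C@H](O)/C=C(/C)I)N1C(=S)SCC1Cc1ccccc1
A1 | alternative 1 | methyl (2Z,4R,5Z,7S,10E)-2-(bromomethyl)-7-(tert-butyldimethylsilyloxy)-10-[(tert-butyldimethylsilyloxy)methyl]-6-methyl-4-[(2S)-2-methylbutanoyloxy]-12-oxododeca-2,5,10-trienoate (seco aldehyde–allyl bromide) | O=C/C=C(/CO[Si](C)(C)C(C)(C)C)CC[C@H](O[Si](C)(C)C(C)(C)C)/C(C)=C\[C@@H](OC(=O)[C@@H](C)CC)/C=C(\CBr)C(=O)OC
A2 | alternative 2 | triene lactone for ring-closing metathesis: α-methylene-γ-butyrolactone bearing at C7 the 1-[(2S)-2-methylbutanoyloxy]allyl group and at C6 the (E)-5-(tert-butyldimethylsilyloxy)-2-[(tert-butyldimethylsilyloxy)methyl]-6-methylhepta-1,6-dienyl chain | C=C1C(=O)O[C@H](/C=C(/CO[Si](C)(C)C(C)(C)C)CC[C@H](O[Si](C)(C)C(C)(C)C)C(C)=C)[C@H]1[C@H](OC(=O)[C@@H](C)CC)C=C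
A3 | alternative 3 | 13-membered bis-allylic ether (oxygen between C6 and C13; O1, O8 and O15 as TBS ethers, O12 as PMB ether) | O1C/C=C(/CO[Si](C)(C)C(C)(C)C)CC[C@H](O[Si](C)(C)C(C)(C)C)/C(C)=C\[C@@H](O[Si](C)(C)C(C)(C)C)/C=C(/COCc2ccc(OC)cc2)C1
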